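**Plan**

- Retrosynthesis: the C5–OOH bond and the C4=C15 alkene go back to a C4=C5 alkene (Schenck ene). The two acyl groups, the C11=C13 methylene and the ester/8-oxygen pair go back to a cis 12,8β-lactone and then to a 3,8-diketone. Ring B is then cut at C9–C10, and the chain at C8–C9 and C6–C7.
- Enabling feature: ring A (C1-C2-C3-C4-C5-C10) is a hidden 2,4-dimethylphenol. The C3 oxygen is para to quaternary C10, C4 and C10 each carry one carbon (C15, C14), and C5 carries the chain, so ring B (C5-C6-C7-C8-C9-C10) can close by para C-alkylation with dearomatisation.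
- Forward: ring A is bought as 2,6-dimethylbenzoic acid and oxygenated at C3. The chain C6–C7(C11–C12)–C8 is joined by an Evans alkylation (C6–C7), and C9 is added as a diazomethyl ketone. Ring B closes in step 11, and a temporary γ-lactone then serves for the C13 methylenation.
- Stereochemistry: C7 comes from (R)-4-benzyl-2-oxazolidinone; C10 from C7 in the ring closure (equatorial arm in a chair); C8 and C3 from substrate-controlled hydride additions; C5 from α-face attack of singlet oxygen opposite the C10 methyl group.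

Key step: step 11

Remark: eudesmane numbering and α/β descriptors (β = the face of the C10 methyl group C14) are used for the bicyclic compounds; those that still lack C13 are named as 13-noreudesmanes, and the target is the (3S,5S,7R,8R,10R) isomer.

Step 1
Reactants: 1 2,6-dimethylbenzoic acid
Product: 2 3-bromo-2,6-dimethylbenzoic acid
Conditions: Br2 (1.05 equiv), AcOH, 25 °C
Reagents that add atoms: bromine, BrBr
Why: Electrophilic aromatic bromination: C3 is ortho to one methyl group, para to the other and meta to the carboxyl group, so monobromination should occur there.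

Step 2
Reactants: 2 3-bromo-2,6-dimethylbenzoic acid
Product: 3 3-hydroxy-2,6-dimethylbenzoic acid
Conditions: Pd2(dba)3 (cat.), 2-di-tert-butylphosphino-2′,4′,6′-triisopropylbiphenyl (cat.), KOH, 1,4-dioxane/H2O, 100 °C; then HCl
Reagents that add atoms: potassium hydroxide, [K+].[OH-]
Why: Palladium-catalysed Buchwald–Hartwig-type C–O coupling of the aryl bromide with hydroxide; the bulky biarylphosphine drives reductive elimination beside the ortho methyl group and the carboxylate is inert.

Step 3
Reactants: 3 3-hydroxy-2,6-dimethylbenzoic acid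
Product: 5 2,6-dimethyl-3-(triisopropylsilyloxy)benzoic acid, via bis-silylated ester 4 (not isolated)
Conditions: i-Pr3SiCl (2.3 equiv), imidazole, DMF, 25 °C; then K2CO3, THF/H2O, 25 °C; then aq. citric acid
Reagents that add atoms: chlorotriisopropylsilane, CC(C)[Si](Cl)(C(C)C)C(C)C
Why: Silylation of both acidic OH groups, then selective hydrolysis of the silyl ester, whose carboxylate is a far better leaving group at silicon than the hindered aryloxide, leaves the phenol as its robust triisopropylsilyl ether.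

Step 4
Reactants: 5 2,6-dimethyl-3-(triisopropylsilyloxy)benzoic acid
Product: 6 [2,6-dimethyl-3-(triisopropylsilyloxy)phenyl]methanol
Conditions: BH3·THF, THF, 0 to 65 °C; then H2O
Reagents that add atoms: none
Why: Borane reduction of a carboxylic acid via the acyloxyborane, which works for ortho,ortho-disubstituted benzoic acids and does not touch the aryl silyl ether.

Step 5
Reactants: 6 [2,6-dimethyl-3-(triisopropylsilyloxy)phenyl]methanol
Product: 7 [3-(bromomethyl)-2,4-dimethylphenoxy]triisopropylsilane
Conditions: CBr4, PPh3, CH2Cl2, 0 °C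
Reagents that add atoms: tetrabromomethane, BrC(Br)(Br)Br
Why: Appel reaction, a neutral SN2 bromination of the primary benzylic alcohol that spares the aryl silyl ether.

Step 6
Reactants: 8 (R)-4-benzyl-2-oxazolidinone; 9 methyl 4-chloro-4-oxobutanoate
Product: 11 methyl 4-[(4R)-4-benzyl-2-oxo-1,3-oxazolidin-3-yl]-4-oxobutanoate, via N-lithio oxazolidinone 10 (not isolated)
Conditions: n-BuLi, THF, -78 °C; then 9, -78 to 0 °C
Reagents that add atoms: none
Why: N-Acylation of the lithiated oxazolidinone by the acid chloride, the standard entry to Evans imides; the methyl ester is far less electrophilic than the acyl chloride.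

Step 7
Reactants: 11 methyl 4-[(4R)-4-benzyl-2-oxo-1,3-oxazolidin-3-yl]-4-oxobutanoate; 7 [3-(bromomethyl)-2,4-dimethylphenoxy]triisopropylsilane
Product: 13 methyl (3R)-4-[(4R)-4-benzyl-2-oxo-1,3-oxazolidin-3-yl]-3-{[2,6-dimethyl-3-(triisopropylsilyloxy)phenyl]methyl}-4-oxobutanoate, via sodium Z-enolate 12 (not isolated)
Conditions: NaN(SiMe3)2, THF, -78 °C; then 7, -78 to -20 °C
Reagents that add atoms: none
Why: Evans asymmetric alkylation: the imide α-CH2 is deprotonated in preference to the ester α-CH2 to give the chelated Z-enolate, and the benzylic bromide enters on the face opposite the benzyl group of the auxiliary, which sets C7 as R.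

Step 8
Reactants: 13 methyl (3R)-4-[(4R)-4-benzyl-2-oxo-1,3-oxazolidin-3-yl]-3-{[2,6-dimethyl-3-(triisopropylsilyloxy)phenyl]methyl}-4-oxobutanoate
Product: 15 (2R)-2-{[2,6-dimethyl-3-(triisopropylsilyloxy)phenyl]methyl}-4-methoxy-4-oxobutanoic acid, via lithium percarboxylate 14 (not isolated)
Conditions: LiOH, H2O2, THF/H2O, 0 °C; then aq. Na2SO3; then HCl (pH 3)
Reagents that add atoms: hydrogen peroxide, OO
Why: Hydroperoxide-mediated cleavage of the Evans imide: LiOOH attacks the exocyclic carbonyl selectively and faster than it attacks the methyl ester, the peracid is reduced by sulfite, and C7 is not epimerised.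

Step 9
Reactants: 15 (2R)-2-{[2,6-dimethyl-3-(triisopropylsilyloxy)phenyl]methyl}-4-methoxy-4-oxobutanoic acid; 16 (trimethylsilyl)diazomethane
Product: 19 methyl (3R)-5-diazo-3-{[2,6-dimethyl-3-(triisopropylsilyloxy)phenyl]methyl}-4-oxopentanoate, via mixed carbonic anhydride 17 (not isolated), via C-silyl diazoketone 18 (not isolated)
Conditions: i-BuOCOCl, N-methylmorpholine, THF, -15 °C; then 16 (2 equiv), MeCN, 0 to 25 °C; then aq. NaHCO3
Reagents that add atoms: none
Why: Arndt–Eistert-type acylation of (trimethylsilyl)diazomethane by a mixed carbonic anhydride, which avoids an acyl chloride and a ketene and so keeps C7 and the half-ester pattern intact; the C-silyl group is lost on aqueous work-up.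

Step 10
Reactants: 19 methyl (3R)-5-diazo-3-{[2,6-dimethyl-3-(triisopropylsilyloxy)phenyl]methyl}-4-oxopentanoate
Product: 20 methyl (3R)-5-diazo-3-[(3-hydroxy-2,6-dimethylphenyl)methyl]-4-oxopentanoate
Conditions: Bu4NF, AcOH, THF, 0 °C
Reagents that add atoms: none
Why: Fluoride-mediated cleavage of the aryl silyl ether, buffered with acetic acid so that neither a free phenoxide nor a strong acid meets the diazoketone or the epimerisable C7.

Step 11
Reactants: 20 methyl (3R)-5-diazo-3-[(3-hydroxy-2,6-dimethylphenyl)methyl]-4-oxopentanoate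
Product: 22 methyl (7R,10S)-3,8-dioxo-13-noreudesma-1,4-dien-12-oate, via diazonium trifluoroacetate 21 (not isolated)
Conditions: CF3CO2H, CH2Cl2, -20 °C (20 added to the acid); then aq. NaHCO3
Reagents that add atoms: none
Why: CF3CO2H protonates the diazo carbon C9 to give the α-keto alkyldiazonium ion 21, and the phenol attacks it through C10, para to the hydroxyl group and perpendicular to the ring plane, with loss of N2; loss of the phenolic proton then gives a dienone that cannot rearomatise because C10 is quaternary. The closest known reaction type is the acid-promoted aryl-participation cyclisation of phenolic diazomethyl ketones to cyclohexadienones, an intramolecular para C-alkylation of a phenol. Ring B (C5-C6-C7-C8-C9-C10) closes 6-exo-tet at C9. C10 is set by C7: in the chair-like transition state the C7 acetate arm lies equatorial, which places C14 cis to the arm (7R gives 10S), whereas attack on the other face needs the arm axial beside the departing N2 or a boat. The step needs bonding at C10 and not at C4 or C5: C5 is meta to the hydroxyl group and not activated, and C10 should win over C4 because the para-quinoid cation and the cross-conjugated dienone are more stable than the ortho-quinoid ones and because C4 is flanked by C3–O and C5 while C10 has the unsubstituted C1 as its neighbour. Trifluoroacetate is a poor nucleophile, so capture of the diazonium ion by the medium should not compete with the tethered arene.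

Step 12
Reactants: 22 methyl (7R,10S)-3,8-dioxo-13-noreudesma-1,4-dien-12-oate
Product: 24 3-oxo-13-noreudesma-1,4-dien-12,8β-olide, via lithium alkoxide 23 (not isolated)
Conditions: LiBH(s-Bu)3 (1.05 equiv), THF, -78 to 0 °C; then AcOH
Reagents that add atoms: none
Why: Hydride reduction of the only isolated ketone with a bulky trialkylborohydride (the cross-conjugated dienone carbonyl is much less electrophilic): hydride comes in equatorially on the α face, away from the syn-axial C10 methyl group, which sets C8 with an axial 8β-oxygen cis to the C7 arm, and the alkoxide closes the cis-fused γ-lactone by intramolecular transesterification.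

Step 13
Reactants: 24 3-oxo-13-noreudesma-1,4-dien-12,8β-olide
Product: 25 3-oxo-13-noreudesm-4-en-12,8β-olide
Conditions: RhCl(PPh3)3 (cat.), H2 (1 atm), benzene/EtOH, 25 °C
Reagents that add atoms: none
Why: Homogeneous hydrogenation with RhCl(PPh3)3 reduces the disubstituted C1=C2 bond of a santonin-type cross-conjugated dienone and leaves the tetrasubstituted C4=C5 bond, the carbonyl groups and the lactone.

Step 14
Reactants: 25 3-oxo-13-noreudesm-4-en-12,8β-olide
Product: 26 3β-hydroxy-13-noreudesm-4-en-12,8β-olide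
Conditions: NaBH4, CeCl3·7H2O, MeOH, -40 to 0 °C
Reagents that add atoms: none
Why: Luche reduction: 1,2-hydride addition to the enone, axial and on the α face, sets C3 as the pseudo-equatorial 3β-alcohol; the lactone is not reduced.

Step 15
Reactants: 26 3β-hydroxy-13-noreudesm-4-en-12,8β-olide
Product: 27 3β-(tert-butyldimethylsilyloxy)-13-noreudesm-4-en-12,8β-olide
Conditions: t-BuMe2SiCl, imidazole, DMF, 25 °C
Reagents that add atoms: tert-butylchlorodimethylsilane, CC(C)(C)[Si](C)(C)Cl
Why: Standard silylation of a secondary allylic alcohol, needed because the next steps use a strong base and hydroxide.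

Step 16
Reactants: 27 3β-(tert-butyldimethylsilyloxy)-13-noreudesm-4-en-12,8β-olide
Product: 29 3β-(tert-butyldimethylsilyloxy)-13-(dimethylamino)eudesm-4-en-12,8β-olide, via lithium enolate 28 (not isolated)
Conditions: LiN(i-Pr)2, THF, -78 °C; then CH2=NMe2+ I-, -78 to 25 °C
Reagents that add atoms: N,N-dimethylmethyleneiminium iodide, C=[N+](C)C.[I-]
Why: Mannich aminomethylation of the lactone lithium enolate with Eschenmoser's salt, the lactone α-CH2 being the only acidic site; the electrophile adds on the convex face, but the C11 centre is removed in the next step.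

Step 17
Reactants: 29 3β-(tert-butyldimethylsilyloxy)-13-(dimethylamino)eudesm-4-en-12,8β-olide
Product: 31 3β-(tert-butyldimethylsilyloxy)eudesma-4,11(13)-dien-12,8β-olide, via trimethylammonium iodide 30 (not isolated)
Conditions: MeI, THF, 25 °C; then aq. NaHCO3, EtOAc, 25 °C
Reagents that add atoms: none
Why: N-Methylation followed by base-induced Hofmann-type β-elimination of trimethylamine, the standard way to an α-methylene γ-lactone.

Step 18
Reactants: 31 3β-(tert-butyldimethylsilyloxy)eudesma-4,11(13)-dien-12,8β-olide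
Product: 33 methyl 3β-(tert-butyldimethylsilyloxy)-8β-hydroxyeudesma-4,11(13)-dien-12-oate, via potassium carboxylate 32 (not isolated)
Conditions: KOH (1.05 equiv), THF/H2O, 0 to 25 °C; evaporate; then MeI, DMF, 0 °C; neutral work-up, used crude at once
Reagents that add atoms: potassium hydroxide, [K+].[OH-]; iodomethane, CI
Why: Saponification of the strained lactone to the hydroxy carboxylate and SN2 O-methylation of the carboxylate with iodomethane under non-acidic conditions, so that the hydroxy ester never meets acid and is taken on without chromatography before it can relactonise.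

Step 19
Reactants: 33 methyl 3β-(tert-butyldimethylsilyloxy)-8β-hydroxyeudesma-4,11(13)-dien-12-oate
Product: 34 methyl 8β-acetoxy-3β-(tert-butyldimethylsilyloxy)eudesma-4,11(13)-dien-12-oate
Conditions: Ac2O, Et3N, 4-(dimethylamino)pyridine (cat.), CH2Cl2, 0 to 25 °C
Reagents that add atoms: acetic anhydride, CC(=O)OC(C)=O
Why: Acylation of the hindered axial 8β-alcohol with acetic anhydride under nucleophilic catalysis by 4-(dimethylamino)pyridine (Steglich-type acylation), which should outrun base-induced relactonisation onto the conjugated ester.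

Step 20
Reactants: 34 methyl 8β-acetoxy-3β-(tert-butyldimethylsilyloxy)eudesma-4,11(13)-dien-12-oate
Product: 35 methyl 8β-acetoxy-3β-hydroxyeudesma-4,11(13)-dien-12-oate
Conditions: HF·pyridine, pyridine/THF, 0 to 25 °C
Reagents that add atoms: none
Why: Fluoride-mediated desilylation with buffered HF·pyridine, which leaves the acetate, the acrylate ester and the allylic alcohol intact.

Step 21
Reactants: 35 methyl 8β-acetoxy-3β-hydroxyeudesma-4,11(13)-dien-12-oate
Product: 36 methyl 8β-acetoxy-3β-(isobutyryloxy)eudesma-4,11(13)-dien-12-oate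
Conditions: (i-PrCO)2O, Et3N, 4-(dimethylamino)pyridine (cat.), CH2Cl2, 25 °C
Reagents that add atoms: isobutyric anhydride, CC(C)C(=O)OC(=O)C(C)C
Why: Acylation of the equatorial allylic 3β-alcohol with isobutyric anhydride under 4-(dimethylamino)pyridine catalysis.

Step 22
Reactants: 36 methyl 8β-acetoxy-3β-(isobutyryloxy)eudesma-4,11(13)-dien-12-oate
Product: 37 methyl 8β-acetoxy-5α-hydroperoxy-3β-(isobutyryloxy)eudesma-4(15),11(13)-dien-12-oate
Conditions: O2, visible light, 5,10,15,20-tetraphenylporphyrin (cat.), CH2Cl2, -20 °C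
Reagents that add atoms: dioxygen, O=O
Why: Schenck ene reaction: singlet oxygen adds to the electron-rich tetrasubstituted C4=C5 bond on the α face, opposite the axial C10 methyl group, bonds to C5 and takes a hydrogen from the C15 methyl group (the C3 hydrogen is deactivated by the geminal acyloxy group and 6α-H is not axial), which sets C5 as the 5α-hydroperoxide and moves the double bond to C4=C15; the acrylate is too electron-poor to react.

**Compound list**

1 | 2,6-dimethylbenzoic acid | Cc1cccc(C)c1C(=O)O | starting material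
2 | 3-bromo-2,6-dimethylbenzoic acid | Cc1ccc(Br)c(C)c1C(=O)O | intermediate
3 | 3-hydroxy-2,6-dimethylbenzoic acid | Cc1ccc(O)c(C)c1C(=O)O | intermediate
4 | triisopropylsilyl 2,6-dimethyl-3-(triisopropylsilyloxy)benzoate | Cc1ccc(O[Si](C(C)C)(C(C)C)C(C)C)c(C)c1C(=O)O[Si](C(C)C)(C(C)C)C(C)C | intermediate
5 | 2,6-dimethyl-3-(triisopropylsilyloxy)benzoic acid | Cc1ccc(O[Si](C(C)C)(C(C)C)C(C)C)c(C)c1C(=O)O | intermediate
6 | [2,6-dimethyl-3-(triisopropylsilyloxy)phenyl]methanol | Cc1ccc(O[Si](C(C)C)(C(C)C)C(C)C)c(C)c1CO | intermediate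
7 | [3-(bromomethyl)-2,4-dimethylphenoxy]triisopropylsilane | Cc1ccc(O[Si](C(C)C)(C(C)C)C(C)C)c(C)c1CBr | intermediate
8 | (R)-4-benzyl-2-oxazolidinone | O=C1N[C@H](Cc2ccccc2)CO1 | starting material
9 | methyl 4-chloro-4-oxobutanoate | COC(=O)CCC(=O)Cl | starting material
10 | lithium salt of (R)-4-benzyl-2-oxazolidinone (N-lithio) | [Li+].O=C1[N-][C@H](Cc2ccccc2)CO1 | intermediate
11 | methyl 4-[(4R)-4-benzyl-2-oxo-1,3-oxazolidin-3-yl]-4-oxobutanoate | COC(=O)CCC(=O)N1[C@H](Cc2ccccc2)COC1=O | intermediate
12 | sodium (Z)-enolate of 11 | [Na+].COC(=O)C/C=C(\[O-])N1[C@H](Cc2ccccc2)COC1=O | intermediate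
13 | methyl (3R)-4-[(4R)-4-benzyl-2-oxo-1,3-oxazolidin-3-yl]-3-{[2,6-dimethyl-3-(triisopropylsilyloxy)phenyl]methyl}-4-oxobutanoate | COC(=O)C[C@@H](Cc1c(C)c(O[Si](C(C)C)(C(C)C)C(C)C)ccc1C)C(=O)N1[C@H](Cc2ccccc2)COC1=O | intermediate
14 | lithium (2R)-2-{[2,6-dimethyl-3-(triisopropylsilyloxy)phenyl]methyl}-4-methoxy-4-oxobutaneperoxoate | [Li+].COC(=O)C[C@@H](Cc1c(C)c(O[Si](C(C)C)(C(C)C)C(C)C)ccc1C)C(=O)O[O-] | intermediate
15 | (2R)-2-{[2,6-dimethyl-3-(triisopropylsilyloxy)phenyl]methyl}-4-methoxy-4-oxobutanoic acid | COC(=O)C[C@@H](Cc1c(C)c(O[Si](C(C)C)(C(C)C)C(C)C)ccc1C)C(=O)O | intermediate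
16 | (trimethylsilyl)diazomethane | C[Si](C)(C)C=[N+]=[N-] | starting material
17 | isobutyl carbonic anhydride of acid 15 (2R) | COC(=O)C[C@@H](Cc1c(C)c(O[Si](C(C)C)(C(C)C)C(C)C)ccc1C)C(=O)OC(=O)OCC(C)C | intermediate
18 | methyl (3R)-5-diazo-3-{[2,6-dimethyl-3-(triisopropylsilyloxy)phenyl]methyl}-4-oxo-5-(trimethylsilyl)pentanoate | COC(=O)C[C@@H](Cc1c(C)c(O[Si](C(C)C)(C(C)C)C(C)C)ccc1C)C(=O)C(=[N+]=[N-])[Si](C)(C)C | intermediate
19 | methyl (3R)-5-diazo-3-{[2,6-dimethyl-3-(triisopropylsilyloxy)phenyl]methyl}-4-oxopentanoate | COC(=O)C[C@@H](Cc1c(C)c(O[Si](C(C)C)(C(C)C)C(C)C)ccc1C)C(=O)C=[N+]=[N-] | intermediate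
20 | methyl (3R)-5-diazo-3-[(3-hydroxy-2,6-dimethylphenyl)methyl]-4-oxopentanoate | COC(=O)C[C@@H](Cc1c(C)c(O)ccc1C)C(=O)C=[N+]=[N-] | intermediate
21 | (3R)-3-[(3-hydroxy-2,6-dimethylphenyl)methyl]-5-methoxy-2,5-dioxopentane-1-diazonium trifluoroacetate | COC(=O)C[C@@H](Cc1c(C)c(O)ccc1C)C(=O)C[N+]#N.[O-]C(=O)C(F)(F)F | intermediate
22 | methyl (7R,10S)-3,8-dioxo-13-noreudesma-1,4-dien-12-oate (7αH, 10β-methyl) | COC(=O)C[C@H]1CC2=C(C)C(=O)C=C[C@]2(C)CC1=O | intermediate
23 | lithium 8β-alkoxide of methyl 8β-hydroxy-3-oxo-13-noreudesma-1,4-dien-12-oate | [Li+].COC(=O)C[C@H]1CC2=C(C)C(=O)C=C[C@]2(C)C[C@H]1[O-] | intermediate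
24 | 3-oxo-13-noreudesma-1,4-dien-12,8β-olide (cis-fused lactone, 7αH, 8αH) | O=C1C[C@H]2CC3=C(C)C(=O)C=C[C@]3(C)C[C@H]2O1 | intermediate
25 | 3-oxo-13-noreudesm-4-en-12,8β-olide | O=C1C[C@H]2CC3=C(C)C(=O)CC[C@]3(C)C[C@H]2O1 | intermediate
26 | 3β-hydroxy-13-noreudesm-4-en-12,8β-olide | O=C1C[C@H]2CC3=C(C)[C@@H](O)CC[C@]3(C)C[C@H]2O1 | intermediate
27 | 3β-(tert-butyldimethylsilyloxy)-13-noreudesm-4-en-12,8β-olide | O=C1C[C@H]2CC3=C(C)[C@@H](O[Si](C)(C)C(C)(C)C)CC[C@]3(C)C[C@H]2O1 | intermediate
28 | lithium enolate of lactone 27 | [Li+].[O-]C1=C[C@H]2CC3=C(C)[C@@H](O[Si](C)(C)C(C)(C)C)CC[C@]3(C)C[C@H]2O1 | intermediate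
29 | 3β-(tert-butyldimethylsilyloxy)-13-(dimethylamino)eudesm-4-en-12,8β-olide (C13 cis to H7) | O=C1[C@H](CN(C)C)[C@H]2CC3=C(C)[C@@H](O[Si](C)(C)C(C)(C)C)CC[C@]3(C)C[C@H]2O1 | intermediate
30 | N-methyl iodide (13-trimethylammonium iodide) of 29 | [I-].O=C1[C@H](C[N+](C)(C)C)[C@H]2CC3=C(C)[C@@H](O[Si](C)(C)C(C)(C)C)CC[C@]3(C)C[C@H]2O1 | intermediate
31 | 3β-(tert-butyldimethylsilyloxy)eudesma-4,11(13)-dien-12,8β-olide | O=C1C(=C)[C@H]2CC3=C(C)[C@@H](O[Si](C)(C)C(C)(C)C)CC[C@]3(C)C[C@H]2O1 | intermediate
32 | potassium 3β-(tert-butyldimethylsilyloxy)-8β-hydroxyeudesma-4,11(13)-dien-12-oate | [K+].[O-]C(=O)C(=C)[C@H]1CC2=C(C)[C@@H](O[Si](C)(C)C(C)(C)C)CC[C@]2(C)C[C@H]1O | intermediate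
33 | methyl 3β-(tert-butyldimethylsilyloxy)-8β-hydroxyeudesma-4,11(13)-dien-12-oate | COC(=O)C(=C)[C@H]1CC2=C(C)[C@@H](O[Si](C)(C)C(C)(C)C)CC[C@]2(C)C[C@H]1O | intermediate
34 | methyl 8β-acetoxy-3β-(tert-butyldimethylsilyloxy)eudesma-4,11(13)-dien-12-oate | COC(=O)C(=C)[C@H]1CC2=C(C)[C@@H](O[Si](C)(C)C(C)(C)C)CC[C@]2(C)C[C@H]1OC(C)=O | intermediate
35 | methyl 8β-acetoxy-3β-hydroxyeudesma-4,11(13)-dien-12-oate | COC(=O)C(=C)[C@H]1CC2=C(C)[C@@H](O)CC[C@]2(C)C[C@H]1OC(C)=O | intermediate
36 | methyl 8β-acetoxy-3β-(isobutyryloxy)eudesma-4,11(13)-dien-12-oate | COC(=O)C(=C)[C@H]1CC2=C(C)[C@@H](OC(=O)C(C)C)CC[C@]2(C)C[C@H]1OC(C)=O | intermediate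
37 | methyl (3S,5S,7R,8R,10R)-8β-acetoxy-5α-hydroperoxy-3β-(isobutyryloxy)eudesma-4(15),11(13)-dien-12-oate | C=C(C(=O)OC)[C@H]1C[C@@]2(OO)C(=C)[C@@H](OC(=O)C(C)C)CC[C@]2(C)C[C@H]1OC(C)=O | target

**Step count and risks**

Total: 22 steps. Longest linear sequence: 21 steps (steps 1 to 5 and 7 to 22, from 1); step 6 is the one-step side branch.

Steps most likely to fail:

Step 11. The diazonium ion may be captured before the arene reaches it (by trifluoroacetate or by the carbonyl oxygen of the C12 ester), C9 may bond to the ortho carbon C4, or it may bond to the other face of C10. The fallback activates the nucleophile instead of the electrophile. Starting from 20, aqueous HBr in Et2O at 0 °C should replace N2 by bromide to give methyl (3R)-5-bromo-3-[(3-hydroxy-2,6-dimethylphenyl)methyl]-4-oxopentanoate F1. One equivalent of KOt-Bu in t-BuOH/THF at 0 °C then forms the potassium phenoxide, which should close ring B by intramolecular para C-alkylation (aryl participation of a phenoxide) and return to the route at 22. No cation is formed that the medium or the ester could trap, the hydrogen-bonded phenoxide oxygen steers the alkylation to carbon, and a single equivalent of base, once it sits on the phenol, is too weak to enolise C7.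

Step 18. Hydroxy ester 33 may close back to lactone 31 with loss of methanol before or during the acetylation of step 19, or hydroxide may add to C13. The fallback acetylates C8 while C12 is at the alcohol level. Starting from 31:
- i-Bu2AlH (CH2Cl2, -78 to 0 °C) should give 3β-(tert-butyldimethylsilyloxy)eudesma-4,11(13)-diene-8β,12-diol F2.
- Et3SiCl/imidazole at -78 °C silylates only the primary allylic alcohol to give the 12-triethylsilyl ether F3.
- Ac2O with 4-(dimethylamino)pyridine gives its 8β-acetate F4.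
- Pyridinium p-toluenesulfonate in MeOH at 0 °C removes only the primary triethylsilyl group to give the 8β-acetoxy 12-alcohol F5.
- MnO2 in CH2Cl2 oxidises it to the 2-substituted acrolein F6.
- NaClO2/NaH2PO4/2-methyl-2-butene (Pinnick oxidation) gives the acrylic acid F7.
- (Trimethylsilyl)diazomethane 16 in MeOH/toluene esterifies it, which returns to the route at 34.

Step 12. Hydride may also add to the dienone carbonyl C3 or in conjugate fashion to C1, so that the two carbonyl groups are not told apart. The fallback gives up the distinction. Starting from 22, RhCl(PPh3)3/H2 first gives methyl 3,8-dioxo-13-noreudesm-4-en-12-oate F8. NaBH4/CeCl3·7H2O in MeOH at -40 °C then reduces both ketones in one operation, each from the α face (axial addition at C3, addition away from the syn-axial C10 methyl group at C8), to give methyl 3β,8β-dihydroxy-13-noreudesm-4-en-12-oate F9. Its 8β-alkoxide closes the lactone in the basic medium, and the sequence returns to the route at 26, replacing steps 12 to 14.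

Further compounds
F1 | step 11 | methyl (3R)-5-bromo-3-[(3-hydroxy-2,6-dimethylphenyl)methyl]-4-oxopentanoate | COC(=O)C[C@@H](Cc1c(C)c(O)ccc1C)C(=O)CBr
F2 | step 18 | 3β-(tert-butyldimethylsilyloxy)eudesma-4,11(13)-diene-8β,12-diol | OCC(=C)[C@H]1CC2=C(C)[C@@H](O[Si](C)(C)C(C)(C)C)CC[C@]2(C)C[C@H]1O
F3 | step 18 | 3β-(tert-butyldimethylsilyloxy)-12-(triethylsilyloxy)eudesma-4,11(13)-dien-8β-ol | CC[Si](CC)(CC)OCC(=C)[C@H]1CC2=C(C)[C@@H](O[Si](C)(C)C(C)(C)C)CC[C@]2(C)C[C@H]1O
F4 | step 18 | 3β-(tert-butyldimethylsilyloxy)-12-(triethylsilyloxy)eudesma-4,11(13)-dien-8β-yl acetate | CC[Si](CC)(CC)OCC(=C)[C@H]1CC2=C(C)[C@@H](O[Si](C)(C)C(C)(C)C)CC[C@]2(C)C[C@H]1OC(C)=O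
F5 | step 18 | 3β-(tert-butyldimethylsilyloxy)-12-hydroxyeudesma-4,11(13)-dien-8β-yl acetate | OCC(=C)[C@H]1CC2=C(C)[C@@H](O[Si](C)(C)C(C)(C)C)CC[C@]2(C)C[C@H]1OC(C)=O
F6 | step 18 | 8β-acetoxy-3β-(tert-butyldimethylsilyloxy)eudesma-4,11(13)-dien-12-al | O=CC(=C)[C@H]1CC2=C(C)[C@@H](O[Si](C)(C)C(C)(C)C)CC[C@]2(C)C[C@H]1OC(C)=O
F7 | step 18 | 8β-acetoxy-3β-(tert-butyldimethylsilyloxy)eudesma-4,11(13)-dien-12-oic acid | OC(=O)C(=C)[C@H]1CC2=C(C)[C@@H](O[Si](C)(C)C(C)(C)C)CC[C@]2(C)C[C@H]1OC(C)=O
F8 | step 12 | methyl 3,8-dioxo-13-noreudesm-4-en-12-oate | COC(=O)C[C@H]1CC2=C(C)C(=O)CC[C@]2(C)CC1=O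
F9 | step 12 | methyl 3β,8β-dihydroxy-13-noreudesm-4-en-12-oate | COC(=O)C[C@H]1CC2=C(C)[C@@H](O)CC[C@]2(C)C[C@H]1O
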